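**Plan**

- Retrosynthesis: the two acetates and the 1,10-oxirane go first, then the ten-membered ring is opened at C8–C9 (metathesis, then saturation). The butenolide is then cut at O–C6 and C11–C12 together, which releases CO2. Last, C5=C6 is cut into iodide 7 (C6, C7, C8, C11, C13) and epoxy aldehyde 11 (C1–C5, C9, C10, C14, C15).
- Enabling feature: C6 is both the γ-carbon of the butenolide ring (O–C6–C7=C11–C12) and the end of the 1,4-dioxygenated (E)-2-ene C3(O)–C4=C5–C6(O). A C3–C4 vinyl oxirane with a C5=C6 alkene and a carbanion at C11 therefore takes up CO2 as a two-bond [3+2] partner.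
- Forward order: the chain is assembled open; the butenolide closes in step 9, the ten-membered carbocycle in step 10 (adjusted in step 11), and the oxirane ring is formed last.
- Stereochemistry: C3 and C4 come from a Sharpless epoxidation; C6 and the 4E alkene come from C4 by 1,3-transfer in step 9. The C7=C11 geometry comes from an anti-carbomagnesiation, 1(10)E from (E)-β-ocimene, and C1/C10 from epoxidation of the outer face of the germacranolide.

Key step: step 9

Remarks on the chemistry: (E)-β-ocimene (8) is assumed to be purchasable as the single geometric isomer. The alkene formed in step 10 is drawn 8Z, but either geometry serves because it is reduced in step 11. Germacrane numbering is used for the macrocycles (ring C1–C10, C11 = butenolide α-carbon, C12 = lactone carbonyl, C13 = CH2O, C14/C15 = methyls on C10/C4).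

**Route**

Step 1
Reactants: 1 2-butyne-1,4-diol
Product: 2 4-[(4-methoxybenzyl)oxy]but-2-yn-1-ol
Conditions: NaH (1 equiv), PMBCl (1 equiv), diol in excess (3 equiv), Bu4NI (cat.), THF/DMF, 0 °C → rt
Reagents that add atoms: 4-methoxybenzyl chloride, COc1ccc(CCl)cc1
Why: Williamson ether synthesis on a symmetric diol used in excess should give the mono-ether; no stereocentre is formed.

Step 2
Reactants: 2 4-[(4-methoxybenzyl)oxy]but-2-yn-1-ol; 3 vinylmagnesium chloride
Product: 5 (2Z)-2-ethenyl-3-iodo-4-[(4-methoxybenzyl)oxy]but-2-en-1-ol, via cyclic alkenylmagnesium alkoxide 4 (not isolated)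
Conditions: CH2=CHMgCl (3.5 equiv), THF/toluene, reflux; then I2, THF, −78 → 0 °C
Reagents that add atoms: iodine, II
Why: Hydroxyl-directed anti-carbomagnesiation of a propargylic alcohol (the vinyl carbon adds to the alkyne carbon next to the alkoxide, C7, while magnesium ends on C11 inside a five-membered alkoxide chelate) followed by iodinolysis with retention should give the tetrasubstituted alkene with iodine cis to CH2OH, which is the C7=C11 geometry needed for lactone closure.

Step 3
Reactants: 5 (2Z)-2-ethenyl-3-iodo-4-[(4-methoxybenzyl)oxy]but-2-en-1-ol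
Product: 6 (2Z)-1-bromo-2-ethenyl-3-iodo-4-[(4-methoxybenzyl)oxy]but-2-ene
Conditions: CBr4, PPh3, 2,6-lutidine, CH2Cl2, 0 °C
Reagents that add atoms: carbon tetrabromide, BrC(Br)(Br)Br
Why: Appel bromination of the primary allylic alcohol under buffered conditions should proceed by SN2 at CH2 without touching the alkene geometry.

Step 4
Reactants: 6 (2Z)-1-bromo-2-ethenyl-3-iodo-4-[(4-methoxybenzyl)oxy]but-2-ene
Product: 7 tributyl{(2Z)-2-ethenyl-3-iodo-4-[(4-methoxybenzyl)oxy]but-2-en-1-yl}phosphonium bromide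
Conditions: PBu3, MeCN, rt
Reagents that add atoms: tributylphosphine, CCCCP(CCCC)CCCC
Why: SN2 quaternisation of the allylic bromide gives the salt for a Wittig reaction, tributyl substitution being chosen because allylic tributylphosphonium ylides favour E-alkenes.

Step 5
Reactants: 8 (E)-β-ocimene [(3E)-3,7-dimethylocta-1,3,6-triene]
Product: 9 (2E,5E)-2,6-dimethylocta-2,5,7-trien-1-ol
Conditions: SeO2 (cat.), t-BuOOH, salicylic acid (cat.), CH2Cl2, 0 °C → rt
Reagents that add atoms: tert-butyl hydroperoxide, CC(C)(C)OO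
Why: Selenium dioxide allylic oxidation (ene reaction, then [2,3]-sigmatropic shift) attacks the most electron-rich, isolated trisubstituted alkene at its E-methyl group, which should give the (E)-allylic alcohol and leave the (E)-diene unit untouched.

Step 6
Reactants: 9 (2E,5E)-2,6-dimethylocta-2,5,7-trien-1-ol
Product: 10 [(2S,3S)-2-methyl-3-[(2E)-3-methylpenta-2,4-dien-1-yl]oxiran-2-yl]methanol
Conditions: Ti(OiPr)4 (cat.), L-(+)-diethyl tartrate (cat.), t-BuOOH, 4 Å MS, CH2Cl2, −20 °C
Reagents that add atoms: tert-butyl hydroperoxide, CC(C)(C)OO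
Why: Sharpless asymmetric epoxidation touches only the allylic-alcohol alkene, and L-(+)-tartrate should deliver oxygen to the face that gives the (2S,3S)-oxirane, which fixes C3 (S) and C4 (S) in germacrane numbering.

Step 7
Reactants: 10 [(2S,3S)-2-methyl-3-[(2E)-3-methylpenta-2,4-dien-1-yl]oxiran-2-yl]methanol
Product: 11 (2R,3S)-2-methyl-3-[(2E)-3-methylpenta-2,4-dien-1-yl]oxirane-2-carbaldehyde
Conditions: Dess–Martin periodinane, pyridine, CH2Cl2, 0 °C → rt
Reagents that add atoms: none
Why: Dess–Martin oxidation under buffered conditions gives the epoxy aldehyde, whose α-carbon is quaternary and cannot epimerise (the descriptor changes only through the priority rules).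

Step 8
Reactants: 7 tributyl{(2Z)-2-ethenyl-3-iodo-4-[(4-methoxybenzyl)oxy]but-2-en-1-yl}phosphonium bromide; 11 (2R,3S)-2-methyl-3-[(2E)-3-methylpenta-2,4-dien-1-yl]oxirane-2-carbaldehyde
Product: 13 1-[({(2Z,4E)-2-iodo-5-[(2S,3S)-2-methyl-3-[(2E)-3-methylpenta-2,4-dien-1-yl]oxiran-2-yl]-3-vinylpenta-2,4-dien-1-yl}oxy)methyl]-4-methoxybenzene, via phosphonium ylide 12 (not isolated)
Conditions: KHMDS (1.0 equiv), THF, −78 °C; then 11, −78 → 0 °C
Reagents that add atoms: none
Why: Wittig olefination with the allylic tributylphosphonium ylide should form the C5=C6 bond with E geometry, while the oxirane centres and the iodoalkene geometry are unaffected.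

Step 9
Reactants: 13 1-[({(2Z,4E)-2-iodo-5-[(2S,3S)-2-methyl-3-[(2E)-3-methylpenta-2,4-dien-1-yl]oxiran-2-yl]-3-vinylpenta-2,4-dien-1-yl}oxy)methyl]-4-methoxybenzene
Product: 16 (5R)-5-[(1E,3S,5E)-3-hydroxy-2,6-dimethylocta-1,5,7-trien-1-yl]-3-{[(4-methoxybenzyl)oxy]methyl}-4-vinylfuran-2(5H)-one, via alkenyllithium 14 (not isolated), via lithium dienoate 15 (not isolated)
Conditions: t-BuLi (2.1 equiv), Et2O, −78 °C; CO2 (g), −78 → −20 °C; AcOH (1.1 equiv); Pd(PPh3)4 (5 mol %), THF, 0 °C → rt
Reagents that add atoms: carbon dioxide, O=C=O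
Why: tert-Butyllithium exchanges the C11 iodide (faster than any attack on the oxirane at −78 °C, alkene geometry retained) and alkenyllithium 14 adds to CO2 to make the C11–C12 bond; after buffering with acetic acid, Pd(0) ionises the C3–C4 vinyl oxirane from the face anti to the C4–O bond to a syn,syn-π-allyl complex over C4–C5–C6 that carries the C3 alkoxide. The carboxylate, held cis to C6 across C7=C11, then attacks the distal allyl terminus C6 anti to palladium and makes the O–C6 bond. The closest known reaction types are the carboxylation of alkenyllithiums with CO2 and the Pd(0)-catalysed 1,4-opening of vinyl oxiranes by carboxylic acids (Tsuji–Trost type lactonisation), here run in one flask. The butenolide closes by 5-exo attack of oxygen on the η3-allyl terminus, the seven-membered alternative at C4 being disfavoured. C6 is set by the C4 oxirane centre through double inversion (the new oxygen enters on the face the oxirane oxygen left, which with the E-C5=C6 alkene gives 6R), the new C4=C5 bond is E because the larger C3 substituent takes the syn position of the allyl unit, and C3 (S) is untouched. The step needs chemoselective I/Li exchange, distal rather than proximal attack and no re-ionisation of the allylic lactone, which the fast exchange at low temperature, the five-ring preference and a low Pd loading at 0 °C with prompt quench should secure.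

Step 10
Reactants: 16 (5R)-5-[(1E,3S,5E)-3-hydroxy-2,6-dimethylocta-1,5,7-trien-1-yl]-3-{[(4-methoxybenzyl)oxy]methyl}-4-vinylfuran-2(5H)-one
Product: 17 (3S,6R,8Z)-3-hydroxy-13-[(4-methoxybenzyl)oxy]germacra-1(10)E,4E,7(11),8-tetraen-12,6-olide
Conditions: Hoveyda–Grubbs II (10 mol %), toluene (1 mM), 50 °C, argon sparge
Reagents that add atoms: none
Why: Ring-closing metathesis between the two terminal vinyl groups (the tri- and tetrasubstituted alkenes are inert) closes the ten-membered carbocycle at C8=C9, whose geometry is irrelevant because it is reduced next.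

Step 11
Reactants: 17 (3S,6R,8Z)-3-hydroxy-13-[(4-methoxybenzyl)oxy]germacra-1(10)E,4E,7(11),8-tetraen-12,6-olide
Product: 18 (3S,6R)-3-hydroxy-13-[(4-methoxybenzyl)oxy]germacra-1(10)E,4E,7(11)-trien-12,6-olide
Conditions: KO2CN=NCO2K, AcOH, MeOH/CH2Cl2, 0 °C → rt
Reagents that add atoms: none
Why: Diimide reduction (concerted syn transfer of H2) should select the only disubstituted alkene over the two trisubstituted alkenes and the tetrasubstituted butenolide alkene, and acidic generation of diimide avoids base at the epimerisable C6.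

Step 12
Reactants: 18 (3S,6R)-3-hydroxy-13-[(4-methoxybenzyl)oxy]germacra-1(10)E,4E,7(11)-trien-12,6-olide
Product: 19 (3S,6R)-3,13-dihydroxygermacra-1(10)E,4E,7(11)-trien-12,6-olide
Conditions: DDQ (1.3 equiv), CH2Cl2/pH 7 buffer (10:1), 0 °C
Reagents that add atoms: none
Why: Oxidative cleavage of the p-methoxybenzyl ether by DDQ (hydride abstraction at the electron-rich benzylic position, then hydrolysis) frees the C13 alcohol under buffered conditions that spare the germacradiene.

Step 13
Reactants: 19 (3S,6R)-3,13-dihydroxygermacra-1(10)E,4E,7(11)-trien-12,6-olide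
Product: 20 (3S,6R)-3,13-diacetoxygermacra-1(10)E,4E,7(11)-trien-12,6-olide
Conditions: Ac2O, pyridine, DMAP (cat.), CH2Cl2, 0 °C → rt
Reagents that add atoms: acetic anhydride, CC(=O)OC(C)=O
Why: DMAP-catalysed acylation converts the primary C13 and the secondary C3 alcohol into the two acetates of the target with retention at C3.

Step 14
Reactants: 20 (3S,6R)-3,13-diacetoxygermacra-1(10)E,4E,7(11)-trien-12,6-olide
Product: 21 (1R,3S,6R,10R)-3,13-diacetoxy-1,10-epoxygermacra-4E,7(11)-dien-12,6-olide
Conditions: mCPBA (1.1 equiv), NaHCO3, CH2Cl2, −20 → 0 °C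
Reagents that add atoms: 3-chloroperoxybenzoic acid, O=C(OO)c1cccc(Cl)c1
Why: Prilezhaev epoxidation should select the electron-rich isolated 1(10) alkene (the 4,5-alkene is flanked by two allylic acyloxy groups, the 7(11)-alkene is conjugated to the lactone), and attack on the exposed outer face of the (E)-alkene in the crown conformation of the germacranolide should give the trans (1R,10R)-oxirane.

**Compound list**

1 | 2-butyne-1,4-diol | OCC#CCO | starting material
2 | 4-[(4-methoxybenzyl)oxy]but-2-yn-1-ol | COc1ccc(COCC#CCO)cc1 | intermediate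
3 | vinylmagnesium chloride | C=C[Mg]Cl | starting material
4 | cyclic alkenylmagnesium alkoxide (2,5-dihydro-1,2-oxamagnesole) | C=CC1=C(COCc2ccc(OC)cc2)[Mg]OC1 | intermediate (not isolated)
5 | (2Z)-2-ethenyl-3-iodo-4-[(4-methoxybenzyl)oxy]but-2-en-1-ol | OC/C(C=C)=C(\I)COCc1ccc(OC)cc1 | intermediate
6 | (2Z)-1-bromo-2-ethenyl-3-iodo-4-[(4-methoxybenzyl)oxy]but-2-ene | BrC/C(C=C)=C(\I)COCc1ccc(OC)cc1 | intermediate
7 | tributyl{(2Z)-2-ethenyl-3-iodo-4-[(4-methoxybenzyl)oxy]but-2-en-1-yl}phosphonium bromide | CCCC[P+](CCCC)(CCCC)C/C(C=C)=C(\I)COCc1ccc(OC)cc1.[Br-] | intermediate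
8 | (E)-β-ocimene | C=C/C(C)=C/CC=C(C)C | starting material
9 | (2E,5E)-2,6-dimethylocta-2,5,7-trien-1-ol | OC/C(C)=C/C/C=C(/C=C)C | intermediate
10 | [(2S,3S)-2-methyl-3-[(2E)-3-methylpenta-2,4-dien-1-yl]oxiran-2-yl]methanol | OC[C@]1(C)O[C@H]1C/C=C(/C=C)C | intermediate
11 | (2R,3S)-2-methyl-3-[(2E)-3-methylpenta-2,4-dien-1-yl]oxirane-2-carbaldehyde | O=C[C@]1(C)O[C@H]1C/C=C(/C=C)C | intermediate
12 | phosphonium ylide of 7 | CCCC[P+](CCCC)(CCCC)[CH-]/C(C=C)=C(\I)COCc1ccc(OC)cc1 | intermediate (not isolated)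
13 | 1-[({(2Z,4E)-2-iodo-5-[(2S,3S)-2-methyl-3-[(2E)-3-methylpenta-2,4-dien-1-yl]oxiran-2-yl]-3-vinylpenta-2,4-dien-1-yl}oxy)methyl]-4-methoxybenzene | COc1ccc(COC/C(I)=C(C=C)/C=C/[C@]2(C)O[C@H]2C/C=C(/C=C)C)cc1 | intermediate
14 | alkenyllithium (13 with lithium in place of iodine, geometry retained) | COc1ccc(COC/C([Li])=C(C=C)/C=C/[C@]2(C)O[C@H]2C/C=C(/C=C)C)cc1 | intermediate (not isolated)
15 | lithium (2Z,4E)-2-{[(4-methoxybenzyl)oxy]methyl}-5-[(2S,3S)-2-methyl-3-[(2E)-3-methylpenta-2,4-dien-1-yl]oxiran-2-yl]-3-vinylpenta-2,4-dienoate | COc1ccc(COC/C(C(=O)[O-])=C(C=C)/C=C/[C@]2(C)O[C@H]2C/C=C(/C=C)C)cc1.[Li+] | intermediate (not isolated)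
16 | (5R)-5-[(1E,3S,5E)-3-hydroxy-2,6-dimethylocta-1,5,7-trien-1-yl]-3-{[(4-methoxybenzyl)oxy]methyl}-4-vinylfuran-2(5H)-one | COc1ccc(COCC2=C(C=C)[C@@H](/C=C(\C)[C@@H](O)C/C=C(/C=C)C)OC2=O)cc1 | intermediate
17 | (3S,6R,8Z)-3-hydroxy-13-[(4-methoxybenzyl)oxy]germacra-1(10)E,4E,7(11),8-tetraen-12,6-olide | COc1ccc(COCC2=C3/C=C\C(C)=C\C[C@H](O)/C(C)=C/[C@H]3OC2=O)cc1 | intermediate
18 | (3S,6R)-3-hydroxy-13-[(4-methoxybenzyl)oxy]germacra-1(10)E,4E,7(11)-trien-12,6-olide | COc1ccc(COCC2=C3CC/C(C)=C/C[C@H](O)/C(C)=C/[C@H]3OC2=O)cc1 | intermediate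
19 | (3S,6R)-3,13-dihydroxygermacra-1(10)E,4E,7(11)-trien-12,6-olide | OCC1=C2CC/C(C)=C/C[C@H](O)/C(C)=C/[C@H]2OC1=O | intermediate
20 | (3S,6R)-3,13-diacetoxygermacra-1(10)E,4E,7(11)-trien-12,6-olide | CC(=O)OCC1=C2CC/C(C)=C/C[C@H](OC(C)=O)/C(C)=C/[C@H]2OC1=O | intermediate
21 | (1R,3S,6R,10R)-3,13-diacetoxy-1,10-epoxygermacra-4E,7(11)-dien-12,6-olide | CC(=O)OCC1=C2CC[C@@]3(C)O[C@@H]3C[C@H](OC(C)=O)/C(C)=C/[C@H]2OC1=O | target

**Step count**

Total: 14 steps. Longest linear sequence: 11 steps (steps 1–4, then 8–14); the second branch (steps 5–7) joins at step 8.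

**Steps most likely to fail, with fallbacks**

1. Step 10 (ring-closing metathesis). The catalyst may be sequestered as a conjugated ruthenium vinylcarbene at the diene terminus, or the chain may oligomerise instead of closing the strained ring. The fallback sets out from 16 and rejoins the route at 21. Shi epoxidation of 16 (D-fructose-derived ketone, Oxone, pH 10.5, 0 °C) should epoxidise the trisubstituted alkene of the terminal diene under reagent control and give (5R)-5-{(1E,3S)-3-hydroxy-2-methyl-4-[(2R,3R)-3-methyl-3-vinyloxiran-2-yl]but-1-en-1-yl}-3-{[(4-methoxybenzyl)oxy]methyl}-4-vinylfuran-2(5H)-one F1; the 4,5-alkene is deactivated by its two allylic oxygens. Metathesis then pairs the butenolide vinyl group with an isolated vinyl group instead of a diene and should give the macrocyclic 8-ene (1R,3S,6R,8Z,10R)-1,10-epoxy-3-hydroxy-13-[(4-methoxybenzyl)oxy]germacra-4E,7(11),8-trien-12,6-olide F2. Diimide reduction (2-nitrobenzenesulfonyl hydrazide, Et3N) gives the saturated ring (1R,3S,6R,10R)-1,10-epoxy-3-hydroxy-13-[(4-methoxybenzyl)oxy]germacra-4E,7(11)-dien-12,6-olide F3, DDQ gives the diol (1R,3S,6R,10R)-1,10-epoxy-3,13-dihydroxygermacra-4E,7(11)-dien-12,6-olide F4, and acetylation (Ac2O, pyridine, DMAP) gives 21. This also replaces the substrate-controlled epoxidation of step 14.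

2. Step 9 (carboxylative lactonisation). In the salt-laden one-flask medium the lactonisation may be incomplete or unselective: proximal attack, loss of the π-allyl complex by elimination to a triene, or erosion at C6 by re-ionisation of the allylic lactone. The fallback sets out from 13 and rejoins at 16, with the two bonds made in separate operations. Iodine–lithium exchange as before, but trapping with allyl chloroformate, gives the isolable ester allyl (2Z,4E)-2-{[(4-methoxybenzyl)oxy]methyl}-5-[(2S,3S)-2-methyl-3-[(2E)-3-methylpenta-2,4-dien-1-yl]oxiran-2-yl]-3-vinylpenta-2,4-dienoate F5. Pd(PPh3)4 with morpholine (THF, 0 °C) then removes the allyl group (Tsuji–Trost deallylation), and the same catalyst effects the vinyl-oxirane lactonisation of the liberated carboxylate under neutral, amine-buffered conditions to give 16.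

3. Step 8 (Wittig union). E/Z control may be poor, or the cross-conjugated ylide may decompose before it meets the hindered aldehyde. The fallback sets out from 6 and rejoins at 13 by a Julia–Kocienski olefination. Bromide 6 with 1-phenyl-1H-tetrazole-5-thiol and Et3N gives the sulfide 5-{[(2Z)-3-iodo-4-[(4-methoxybenzyl)oxy]-2-vinylbut-2-en-1-yl]sulfanyl}-1-phenyl-1H-tetrazole F6. Oxidation (ammonium molybdate, H2O2, EtOH, 0 °C) gives the sulfone 5-{[(2Z)-3-iodo-4-[(4-methoxybenzyl)oxy]-2-vinylbut-2-en-1-yl]sulfonyl}-1-phenyl-1H-tetrazole F7. Deprotonation (KHMDS, DME, −60 °C) and addition of 11 should give 13 with the E-C5=C6 alkene.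

Further compounds
F1 | step 10 | (5R)-5-{(1E,3S)-3-hydroxy-2-methyl-4-[(2R,3R)-3-methyl-3-vinyloxiran-2-yl]but-1-en-1-yl}-3-{[(4-methoxybenzyl)oxy]methyl}-4-vinylfuran-2(5H)-one | COc1ccc(COCC2=C(C=C)[C@@H](/C=C(\C)[C@@H](O)C[C@H]3O[C@]3(C)C=C)OC2=O)cc1
F2 | step 10 | (1R,3S,6R,8Z,10R)-1,10-epoxy-3-hydroxy-13-[(4-methoxybenzyl)oxy]germacra-4E,7(11),8-trien-12,6-olide | COc1ccc(COCC2=C3/C=C\[C@@]4(C)O[C@@H]4C[C@H](O)/C(C)=C/[C@H]3OC2=O)cc1
F3 | step 10 | (1R,3S,6R,10R)-1,10-epoxy-3-hydroxy-13-[(4-methoxybenzyl)oxy]germacra-4E,7(11)-dien-12,6-olide | COc1ccc(COCC2=C3CC[C@@]4(C)O[C@@H]4C[C@H](O)/C(C)=C/[C@H]3OC2=O)cc1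
F4 | step 10 | (1R,3S,6R,10R)-1,10-epoxy-3,13-dihydroxygermacra-4E,7(11)-dien-12,6-olide | OCC1=C2CC[C@@]3(C)O[C@@H]3C[C@H](O)/C(C)=C/[C@H]2OC1=O
F5 | step 9 | allyl (2Z,4E)-2-{[(4-methoxybenzyl)oxy]methyl}-5-[(2S,3S)-2-methyl-3-[(2E)-3-methylpenta-2,4-dien-1-yl]oxiran-2-yl]-3-vinylpenta-2,4-dienoate | COc1ccc(COC/C(C(=O)OCC=C)=C(C=C)/C=C/[C@]2(C)O[C@H]2C/C=C(/C=C)C)cc1
F6 | step 8 | 5-{[(2Z)-3-iodo-4-[(4-methoxybenzyl)oxy]-2-vinylbut-2-en-1-yl]sulfanyl}-1-phenyl-1H-tetrazole | COc1ccc(COC/C(I)=C(C=C)/CSc2nnnn2-c2ccccc2)cc1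
F7 | step 8 | 5-{[(2Z)-3-iodo-4-[(4-methoxybenzyl)oxy]-2-vinylbut-2-en-1-yl]sulfonyl}-1-phenyl-1H-tetrazole | COc1ccc(COC/C(I)=C(C=C)/CS(=O)(=O)c2nnnn2-c2ccccc2)cc1
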